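## Retrosynthetic overview

1. Target 18 is a linear chain of five benzene rings joined by four ether oxygens, with thirteen hydroxyls and no stereocentre. Rings are lettered A to E from the 2,4,6-trihydroxyphenyl end, and position 1 of each ring is the carbon bonded to the ether oxygen that points toward ring A (for ring A, its only ether carbon).
2. The last disconnection is the eleven methyl ethers of 17. The key disconnection takes the C–O bonds at position 4 of ring A and position 5 of ring B in 17 back to C–H bonds in 15. It rests on one feature: of all oxygen-bearing carbons of the target, only carbon 4 of ring A (between the C–H carbons 3 and 5) and carbon 5 of ring B (between the C–H carbons 4 and 6) have hydrogen on both neighbours. In 15, therefore, these two are the only aryl C–H bonds without an ortho substituent; positions 3 and 5 of ring A, 4 and 6 of ring B, 2 and 6 of ring C, 2 of ring D, and 2 and 6 of ring E each lie next to a methoxy or aryloxy group.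
3. 15 is cut at its four ether oxygens. No ring is constructed; all five benzene rings are bought. A–O–B comes from an SNAr reaction, and C–O–D, B–O–C and D–O–E from Ullmann couplings in which the crowded partner is always the phenoxide. Each formyl group that activates a halide is then converted into the next phenol by Baeyer–Villiger oxidation.
4. Order of bond formation: A–O–B (steps 1–2) and C–O–D (steps 3–4) in parallel, then B–O–C (step 5), D–O–E (steps 6–7), the two C–O bonds at position 4 of ring A and position 5 of ring B (step 8), and deprotection (step 9). Methyl ethers are used throughout because they offer the borylation catalyst no unhindered aryl C–H bond.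

Key step: step 8

Assumption: 6-bromo-2,3,4-trimethoxybenzaldehyde (8) is not taken as a catalogue item and is made in step 3; building blocks 1, 2, 6, 9 and 14 are commercial.

## Route

Step 1
Reactants: 1 2,6-dimethoxyphenol; 2 2-fluoro-6-methoxybenzaldehyde
Product: 3 2-(2,6-dimethoxyphenoxy)-6-methoxybenzaldehyde
Conditions: K2CO3, DMF, 120 °C, argon
Reagents that add atoms: none
Why: Nucleophilic aromatic substitution, in which the phenoxide of 1 adds at the fluorine-bearing carbon of 2 to give a Meisenheimer adduct stabilised by the ortho formyl group and fluoride leaves; the methoxy group meta to fluorine does not interfere.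

Step 2
Reactants: 3 2-(2,6-dimethoxyphenoxy)-6-methoxybenzaldehyde
Product: 5 2-(2,6-dimethoxyphenoxy)-6-methoxyphenol, via aryl formate 4 (not isolated)
Conditions: mCPBA, CH2Cl2, 0 °C to rt; then K2CO3 (cat.), MeOH, rt
Reagents that add atoms: mCPBA (3-chloroperbenzoic acid), OOC(=O)c1cccc(Cl)c1
Why: Baeyer–Villiger oxidation, in which the electron-rich 2,6-dioxygenated aryl group migrates in preference to hydrogen to give formate 4, and methanolysis then frees the hydroxyl at position 2 of ring B, between the aryloxy and methoxy groups.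

Step 3
Reactants: 6 5-bromo-1,2,3-trimethoxybenzene
Product: 8 6-bromo-2,3,4-trimethoxybenzaldehyde, via alpha-chloro ether 7 (not isolated)
Conditions: Cl2CHOMe, TiCl4, CH2Cl2, −10 to 0 °C; then ice-water
Reagents that add atoms: dichloromethyl methyl ether, COC(Cl)Cl; water, O
Why: Rieche formylation (Friedel–Crafts type), in which the TiCl4-activated chloro(methoxy)methyl cation attacks the only kind of ring C–H in 6 (two symmetry-equivalent positions, ortho and para to methoxy groups) and aqueous work-up hydrolyses 7 to the aldehyde.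

Step 4
Reactants: 9 4-bromo-2,6-dimethoxyphenol; 8 6-bromo-2,3,4-trimethoxybenzaldehyde
Product: 10 6-(4-bromo-2,6-dimethoxyphenoxy)-2,3,4-trimethoxybenzaldehyde
Conditions: CuI (10 mol%), picolinic acid (20 mol%), K3PO4, DMSO, 80 °C, argon
Reagents that add atoms: none
Why: Ullmann-type C–O coupling, in which the hindered phenoxide of 9 is arylated at the C–Br bond of 8, activated by the ortho formyl group through electron withdrawal and carbonyl coordination to copper, while the bromide of 9 sits para to a phenoxide oxygen and should be far slower in oxidative addition.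

Step 5
Reactants: 5 2-(2,6-dimethoxyphenoxy)-6-methoxyphenol; 10 6-(4-bromo-2,6-dimethoxyphenoxy)-2,3,4-trimethoxybenzaldehyde
Product: 11 6-{4-[2-(2,6-dimethoxyphenoxy)-6-methoxyphenoxy]-2,6-dimethoxyphenoxy}-2,3,4-trimethoxybenzaldehyde
Conditions: CuI (10 mol%), picolinic acid (20 mol%), K3PO4, DMSO, 100 °C, argon
Reagents that add atoms: none
Why: Ullmann-type C–O coupling of a 2,6-disubstituted phenol with an aryl bromide that has no ortho substituent, the pairing this copper/picolinic acid system handles well; the aldehyde on ring D is a spectator.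

Step 6
Reactants: 11 6-{4-[2-(2,6-dimethoxyphenoxy)-6-methoxyphenoxy]-2,6-dimethoxyphenoxy}-2,3,4-trimethoxybenzaldehyde
Product: 13 6-{4-[2-(2,6-dimethoxyphenoxy)-6-methoxyphenoxy]-2,6-dimethoxyphenoxy}-2,3,4-trimethoxyphenol, via formate ester 12 (not isolated)
Conditions: mCPBA (1.2 equiv), CH2Cl2, 0 °C to rt; then K2CO3 (cat.), MeOH, rt
Reagents that add atoms: mCPBA (3-chloroperbenzoic acid), OOC(=O)c1cccc(Cl)c1
Why: Baeyer–Villiger oxidation as in step 2, where the formyl group on ring D lies between an aryloxy and a methoxy group so that aryl migration to formate 12 is favoured and methanolysis frees the hydroxyl at position 6 of ring D; the peracid is kept near one equivalent to spare the electron-rich rings.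

Step 7
Reactants: 13 6-{4-[2-(2,6-dimethoxyphenoxy)-6-methoxyphenoxy]-2,6-dimethoxyphenoxy}-2,3,4-trimethoxyphenol; 14 5-iodo-1,2,3-trimethoxybenzene
Product: 15 1-[2-(2,6-dimethoxyphenoxy)-6-methoxyphenoxy]-3,5-dimethoxy-4-[3,4,5-trimethoxy-2-(3,4,5-trimethoxyphenoxy)phenoxy]benzene (dideoxy undeca-O-methyl pentamer)
Conditions: CuI (10 mol%), picolinic acid (20 mol%), K3PO4, DMSO, 90 °C, argon
Reagents that add atoms: none
Why: Ullmann-type C–O coupling of the di-ortho-substituted ring D phenoxide with an unhindered aryl iodide, again with the steric load on the nucleophile only.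

Step 8
Reactants: 15 dideoxy undeca-O-methyl pentamer
Product: 17 3,5-dimethoxy-4-{5-hydroxy-3-methoxy-2-[3,5-dimethoxy-4-(3,4,5-trimethoxy-2-(3,4,5-trimethoxyphenoxy)phenoxy)phenoxy]phenoxy}phenol (undeca-O-methyl pentamer diol), via bis-boronate 16 (not isolated)
Conditions: [Ir(OMe)(cod)]2 (3 mol%), 4,4'-di-tert-butyl-2,2'-bipyridine (6 mol%), B2pin2 (3 equiv), THF, 80 °C (sealed tube); then NaBO3·4H2O, THF/H2O, rt
Reagents that add atoms: bis(pinacolato)diboron, CC1(C)OB(OC1(C)C)B1OC(C)(C)C(C)(C)O1 (boron is carried only in 16); sodium perborate, [Na+].[O-]OB=O (source of the two new hydroxyl oxygens)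
Why: Iridium-catalysed aromatic C–H borylation followed by oxidation of the C–B bonds in the same flask: the tris(boryl) complex of trivalent iridium carrying the bipyridine ligand cleaves an aryl C–H bond, releases the aryl pinacol boronate by C–B reductive elimination and is regenerated by B2pin2. The closest known reaction type is the one-pot borylation–oxidation of 1,2,3-trisubstituted benzenes to 3,4,5-trisubstituted phenols, which is the substitution pattern of rings A and B in 15. No ring is closed and no stereocentre is formed. The step needs site selectivity for the C–H bonds at position 4 of ring A and position 5 of ring B and completeness at both; the crowded iridium centre does not reach a C–H bond with an ortho substituent, and in 15 every other ring hydrogen (positions 3 and 5 of ring A, 4 and 6 of ring B, 2 and 6 of ring C, 2 of ring D, 2 and 6 of ring E) lies next to a methoxy or aryloxy group, while the methyl ethers expose only sp3 C–H bonds. An excess of B2pin2 should carry both sites through, after which no open position remains for further borylation. Perborate then adds to each boron and the aryl group migrates to oxygen with retention of position, so each hydroxyl should end where the boron was.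

Step 9
Reactants: 17 undeca-O-methyl pentamer diol
Product: 18 2-{2-[4-(2-(3,4,5-trihydroxyphenoxy)-3,4,5-trihydroxyphenoxy)-3,5-dihydroxyphenoxy]-3,5-dihydroxyphenoxy}benzene-1,3,5-triol (CNP0243665.0)
Conditions: BBr3 (30 equiv), CH2Cl2, −78 °C to rt, argon; then H2O, 0 °C
Reagents that add atoms: none
Why: Lewis-acid ether cleavage, in which BBr3 binds each methoxy oxygen and bromide attacks the methyl carbon in an SN2 step; the diaryl ether oxygens carry no sp3 carbon and persist, and hydrolysis of the aryl borates should free all thirteen hydroxyls.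

## Compound list

1 | 2,6-dimethoxyphenol | COc1cccc(OC)c1O | starting material
2 | 2-fluoro-6-methoxybenzaldehyde | COc1cccc(F)c1C=O | starting material
3 | 2-(2,6-dimethoxyphenoxy)-6-methoxybenzaldehyde | COc1cccc(Oc2c(OC)cccc2OC)c1C=O | intermediate
4 | 2-(2,6-dimethoxyphenoxy)-6-methoxyphenyl formate | COc1cccc(Oc2c(OC)cccc2OC)c1OC=O | intermediate (not isolated)
5 | 2-(2,6-dimethoxyphenoxy)-6-methoxyphenol | COc1cccc(Oc2c(OC)cccc2OC)c1O | intermediate
6 | 5-bromo-1,2,3-trimethoxybenzene | COc1cc(Br)cc(OC)c1OC | starting material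
7 | 1-bromo-2-[chloro(methoxy)methyl]-3,4,5-trimethoxybenzene (racemic, transient) | COc1cc(Br)c(C(Cl)OC)c(OC)c1OC | intermediate (not isolated)
8 | 6-bromo-2,3,4-trimethoxybenzaldehyde | COc1cc(Br)c(C=O)c(OC)c1OC | intermediate
9 | 4-bromo-2,6-dimethoxyphenol | COc1cc(Br)cc(OC)c1O | starting material
10 | 6-(4-bromo-2,6-dimethoxyphenoxy)-2,3,4-trimethoxybenzaldehyde | COc1cc(Oc2c(OC)cc(Br)cc2OC)c(C=O)c(OC)c1OC | intermediate
11 | 6-{4-[2-(2,6-dimethoxyphenoxy)-6-methoxyphenoxy]-2,6-dimethoxyphenoxy}-2,3,4-trimethoxybenzaldehyde | COc1cccc(OC)c1Oc1cccc(OC)c1Oc1cc(OC)c(Oc2cc(OC)c(OC)c(OC)c2C=O)c(OC)c1 | intermediate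
12 | 6-{4-[2-(2,6-dimethoxyphenoxy)-6-methoxyphenoxy]-2,6-dimethoxyphenoxy}-2,3,4-trimethoxyphenyl formate | COc1cccc(OC)c1Oc1cccc(OC)c1Oc1cc(OC)c(Oc2cc(OC)c(OC)c(OC)c2OC=O)c(OC)c1 | intermediate (not isolated)
13 | 6-{4-[2-(2,6-dimethoxyphenoxy)-6-methoxyphenoxy]-2,6-dimethoxyphenoxy}-2,3,4-trimethoxyphenol | COc1cccc(OC)c1Oc1cccc(OC)c1Oc1cc(OC)c(Oc2cc(OC)c(OC)c(OC)c2O)c(OC)c1 | intermediate
14 | 5-iodo-1,2,3-trimethoxybenzene | COc1cc(I)cc(OC)c1OC | starting material
15 | 1-[2-(2,6-dimethoxyphenoxy)-6-methoxyphenoxy]-3,5-dimethoxy-4-[3,4,5-trimethoxy-2-(3,4,5-trimethoxyphenoxy)phenoxy]benzene (dideoxy undeca-O-methyl pentamer, lacking the oxygens at position 4 of ring A and position 5 of ring B) | COc1cccc(OC)c1Oc1cccc(OC)c1Oc1cc(OC)c(Oc2cc(OC)c(OC)c(OC)c2Oc2cc(OC)c(OC)c(OC)c2)c(OC)c1 | intermediate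
16 | bis(4,4,5,5-tetramethyl-1,3,2-dioxaborolan-2-yl) derivative of 15, boron at position 4 of ring A and position 5 of ring B (bis-boronate) | COc1cc(B2OC(C)(C)C(C)(C)O2)cc(OC)c1Oc1cc(B2OC(C)(C)C(C)(C)O2)cc(OC)c1Oc1cc(OC)c(Oc2cc(OC)c(OC)c(OC)c2Oc2cc(OC)c(OC)c(OC)c2)c(OC)c1 | intermediate (not isolated)
17 | 3,5-dimethoxy-4-{5-hydroxy-3-methoxy-2-[3,5-dimethoxy-4-(3,4,5-trimethoxy-2-(3,4,5-trimethoxyphenoxy)phenoxy)phenoxy]phenoxy}phenol (undeca-O-methyl pentamer diol, free hydroxyls at position 4 of ring A and position 5 of ring B) | COc1cc(O)cc(OC)c1Oc1cc(O)cc(OC)c1Oc1cc(OC)c(Oc2cc(OC)c(OC)c(OC)c2Oc2cc(OC)c(OC)c(OC)c2)c(OC)c1 | intermediate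
18 | 2-{2-[4-(2-(3,4,5-trihydroxyphenoxy)-3,4,5-trihydroxyphenoxy)-3,5-dihydroxyphenoxy]-3,5-dihydroxyphenoxy}benzene-1,3,5-triol (CNP0243665.0) | Oc1cc(O)c(Oc2cc(O)cc(O)c2Oc2cc(O)c(Oc3cc(O)c(O)c(O)c3Oc3cc(O)c(O)c(O)c3)c(O)c2)c(O)c1 | target

## Step count and risks

Total step count: 9. Longest linear sequence: 7 steps (steps 3, 4, 5, 6, 7, 8, 9; the arm of steps 1 and 2 joins at step 5 and is equally long).

Steps most likely to fail:

1. Step 8. The second borylation may stall on the large, Lewis-basic polyether, leaving mono-hydroxylated material, or forcing conditions may erode the steric control and allow borylation next to a methoxy group. The fallback carries both oxygens in from the start as methyl ethers and gives up the late-stage economy; it sets out from 10 and returns to the route at 18. Commercial 2,4,6-trimethoxyphenol and 2-bromo-4,6-dimethoxybenzaldehyde would be joined under the conditions of step 4 to give 2-(2,4,6-trimethoxyphenoxy)-4,6-dimethoxybenzaldehyde F1. mCPBA oxidation would pass through 2-(2,4,6-trimethoxyphenoxy)-4,6-dimethoxyphenyl formate F2, and methanolysis would give 2-(2,4,6-trimethoxyphenoxy)-4,6-dimethoxyphenol F3. Ullmann coupling of F3 with 10, as in step 5, would give 6-{4-[2-(2,4,6-trimethoxyphenoxy)-4,6-dimethoxyphenoxy]-2,6-dimethoxyphenoxy}-2,3,4-trimethoxybenzaldehyde F4. Baeyer–Villiger oxidation would pass through the corresponding 2,3,4-trimethoxyphenyl formate F5 to the corresponding 2,3,4-trimethoxyphenol F6. Coupling of F6 with 14, as in step 7, would give the trideca-O-methyl ether of 18 F7, and BBr3 would then cleave all thirteen methyl ethers to 18.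

2. Step 4. Chemoselectivity between the two aryl bromides may be lost, so that the phenoxide of 9 is also arylated by product 10 or by 9 itself and ether oligomers form. The fallback removes the competing halide by changing the order of assembly; it sets out from 9 (with 5) and returns at 11. 9 would be benzylated (BnBr, K2CO3, DMF) to 2-(benzyloxy)-5-bromo-1,3-dimethoxybenzene F8. Ullmann coupling of F8 with 5 under the conditions of step 5 would give 2-(benzyloxy)-5-[2-(2,6-dimethoxyphenoxy)-6-methoxyphenoxy]-1,3-dimethoxybenzene F9. Hydrogenolysis (H2, palladium on carbon, EtOAc) would free 4-[2-(2,6-dimethoxyphenoxy)-6-methoxyphenoxy]-2,6-dimethoxyphenol F10. F10 would then be coupled with 8, now the only aryl halide in the flask, under the conditions of step 4 to give 11.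

3. Step 9. Cleavage of the eleven methyl ethers may be incomplete and give mixtures of partly methylated products, and the pyrogallol-type rings D and E may oxidise in air during isolation of the free polyphenol. The fallback replaces direct isolation by a derivatise, purify and release sequence; it sets out from 17 and returns at 18. The crude product of the BBr3 treatment would be acetylated (Ac2O, pyridine, DMAP) to the trideca-O-acetate of 18 F11. F11 would be purified on silica, where partly methylated acetates separate and can be returned to BBr3. Acid methanolysis (HCl in MeOH generated from AcCl, rt, argon) would then release 18 under non-oxidising conditions.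

## Further compounds

F1 | step 8 | 2-(2,4,6-trimethoxyphenoxy)-4,6-dimethoxybenzaldehyde | COc1cc(OC)c(Oc2cc(OC)cc(OC)c2C=O)c(OC)c1
F2 | step 8 | 2-(2,4,6-trimethoxyphenoxy)-4,6-dimethoxyphenyl formate | COc1cc(OC)c(Oc2cc(OC)cc(OC)c2OC=O)c(OC)c1
F3 | step 8 | 2-(2,4,6-trimethoxyphenoxy)-4,6-dimethoxyphenol | COc1cc(OC)c(Oc2cc(OC)cc(OC)c2O)c(OC)c1
F4 | step 8 | 6-{4-[2-(2,4,6-trimethoxyphenoxy)-4,6-dimethoxyphenoxy]-2,6-dimethoxyphenoxy}-2,3,4-trimethoxybenzaldehyde | COc1cc(OC)c(Oc2cc(OC)cc(OC)c2Oc2cc(OC)c(Oc3cc(OC)c(OC)c(OC)c3C=O)c(OC)c2)c(OC)c1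
F5 | step 8 | 6-{4-[2-(2,4,6-trimethoxyphenoxy)-4,6-dimethoxyphenoxy]-2,6-dimethoxyphenoxy}-2,3,4-trimethoxyphenyl formate | COc1cc(OC)c(Oc2cc(OC)cc(OC)c2Oc2cc(OC)c(Oc3cc(OC)c(OC)c(OC)c3OC=O)c(OC)c2)c(OC)c1
F6 | step 8 | 6-{4-[2-(2,4,6-trimethoxyphenoxy)-4,6-dimethoxyphenoxy]-2,6-dimethoxyphenoxy}-2,3,4-trimethoxyphenol | COc1cc(OC)c(Oc2cc(OC)cc(OC)c2Oc2cc(OC)c(Oc3cc(OC)c(OC)c(OC)c3O)c(OC)c2)c(OC)c1
F7 | step 8 | trideca-O-methyl ether of 18 | COc1cc(OC)c(Oc2cc(OC)cc(OC)c2Oc2cc(OC)c(Oc3cc(OC)c(OC)c(OC)c3Oc3cc(OC)c(OC)c(OC)c3)c(OC)c2)c(OC)c1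
F8 | step 4 | 2-(benzyloxy)-5-bromo-1,3-dimethoxybenzene | COc1cc(Br)cc(OC)c1OCc1ccccc1
F9 | step 4 | 2-(benzyloxy)-5-[2-(2,6-dimethoxyphenoxy)-6-methoxyphenoxy]-1,3-dimethoxybenzene | COc1cccc(OC)c1Oc1cccc(OC)c1Oc1cc(OC)c(OCc2ccccc2)c(OC)c1
F10 | step 4 | 4-[2-(2,6-dimethoxyphenoxy)-6-methoxyphenoxy]-2,6-dimethoxyphenol | COc1cccc(OC)c1Oc1cccc(OC)c1Oc1cc(OC)c(O)c(OC)c1
F11 | step 9 | trideca-O-acetate of 18 | CC(=O)Oc1cc(OC(C)=O)c(Oc2cc(OC(C)=O)cc(OC(C)=O)c2Oc2cc(OC(C)=O)c(Oc3cc(OC(C)=O)c(OC(C)=O)c(OC(C)=O)c3Oc3cc(OC(C)=O)c(OC(C)=O)c(OC(C)=O)c3)c(OC(C)=O)c2)c(OC(C)=O)c1
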